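Ring B (C1, C2, C3, C4, C4a, C8a) shares the C4a–C8a edge with the dimethoxybenzene ring A. Its two benzylic carbons C1 and C4 can therefore serve as the ends of an o-quinodimethane, and C2–C3 as a two-carbon dienophile. The plan cuts C1–C2 and C3–C4. Light turns a 2-benzylbenzaldehyde (formyl carbon = C4, diarylmethane carbon = C1) into its dienol, which a titanium–TADDOL template unites with an N-crotonoyl imide. This single operation closes ring B, forms both bonds and sets C1 to C4, among them the 1,2-trans pair of the target. Afterwards the acyl group becomes the C3 methyl group and C4–OH leaves as water.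

Key step: step 3

Remarks on the chemistry:
- Numbering: all bicyclic compounds carry the numbering of the target (C1 = aryl-bearing methine, C2 = methyl-bearing methine, then C3, C4, C4a, C8a; ring A = fused dimethoxybenzene). The target is (1R,2S), 1,2-trans.
- Assumption on the ligand: (R,R)-TADDOLate–titanium complexes normally steer cycloadditions to the Cα-Re face of 3-enoyloxazolidinones. The Cα-Si face is needed here, so the (S,S) antipode is chosen. Both antipodes are commercial, and the choice is reversed if the first adduct shows the opposite sense.
- Acid sensitivity: the diarylmethane aldehyde cyclodehydrates readily to 2,3,6,7-tetramethoxyanthracene under Brønsted or strong Lewis acids. It is therefore made under basic conditions and meets only a chloride-free, alkoxide-type titanium(IV) species.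

Step 1
Reactants: 1 (2-formyl-4,5-dimethoxyphenyl)boronic acid; 2 3,4-dimethoxybenzyl chloride
Product: 3 2-(3,4-dimethoxybenzyl)-4,5-dimethoxybenzaldehyde
Conditions: Pd(OAc)2 (2 mol%), SPhos (4 mol%), K3PO4 (2 equiv), toluene/H2O (10:1), 80 °C
Reagents that add atoms: none
Why: The sp2–sp3 Suzuki–Miyaura coupling of benzylic halides with 2-formylarylboronic acids is established, the position of boron fixes where the benzyl group enters, and the acid-free medium excludes both cyclo-oligomerisation of the veratryl electrophile and Bradsher-type cyclodehydration of the product aldehyde.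

Step 2
Reactants: 4 oxazolidin-2-one; 5 (E)-crotonyl chloride
Product: 7 (E)-3-(but-2-enoyl)oxazolidin-2-one, via lithium oxazolidinonide 6 (not isolated)
Conditions: n-BuLi (1.0 equiv), THF, −78 °C; then 5, −78 → 0 °C; recrystallisation
Reagents that add atoms: none
Why: N-Acylation of the lithiated carbamate by an acid chloride is the standard imide synthesis, it avoids amine bases that could deconjugate the crotonoyl unit through a vinylketene, and crystallisation should remove any Z isomer brought in by the acid chloride.

Step 3
Reactants: 3 2-(3,4-dimethoxybenzyl)-4,5-dimethoxybenzaldehyde; 7 (E)-3-(but-2-enoyl)oxazolidin-2-one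
Product: 9 (1R,2S,3R,4R)-1-(3,4-dimethoxyphenyl)-4-hydroxy-6,7-dimethoxy-2-methyl-3-[(2-oxooxazolidin-3-yl)carbonyl]tetralin (aryl/OH/acyl on one face; methyl on the other), via (E,E)-photodienol 8 (not isolated)
Conditions: (S,S)-TADDOL (1.3 equiv), Ti(OiPr)4 (1.2 equiv), 4 Å MS, toluene, rt, liberated iPrOH evaporated; then 3, 7 (1.2 equiv), degassed toluene, hν (365 nm LED), 0 °C; aq. NaHCO3 work-up
Reagents that add atoms: none
Why: Excitation of the aldehyde is followed by 1,5-hydrogen transfer from the doubly benzylic CH2 to the carbonyl oxygen, and of the dienols so formed only 8, with OH and aryl both turned away from the diene interior, lives long enough to exchange onto the TADDOLate–titanium alkoxide, which also binds the carbonyl groups of 7. The closest known reaction type is the titanium alkoxide/TADDOL-promoted enantioselective photoenolisation/Diels–Alder reaction of 2-alkylbenzaldehydes with α,β-unsaturated carbonyl compounds, supported by Ti–TADDOLate Diels–Alder chemistry of 3-enoyloxazolidinones and by the long-known trapping of photoenols of 2-benzylbenzaldehydes. Ring B closes by an intermolecular, metal-templated, concerted suprafacial [4π+2π] cycloaddition that forms C1–C2 and C3–C4 in one event and is driven by recovery of the aromatic sextet of ring A. The 1,4-cis relation comes from the E,E geometry of the diene, the 3,4-cis relation from endo placement of the imide carbonyl enforced by the O–Ti–O bridge, the 2,3-trans and hence 1,2-trans relation from the E alkene, and the absolute sense (addition to the Cα-Si face) from the ligand aryl groups that cover the Cα-Re face. Regioselectivity is needed because both diene termini carry donors: the oxygen donor is the stronger, places the larger HOMO coefficient on C1, which pairs with the β-carbon of the imide, and the titanium tether between the C4 oxygen and the acyl group acts in the same direction. Chemoselectivity rests on the weak, chloride-free Lewis acid, which neither triggers attack of the electron-rich benzyl ring on the aldehyde nor ionises the new benzylic alcohol, on the low reactivity of unbound 7, which suppresses the untemplated racemic pathway, and on a wavelength that only 3 absorbs.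

Step 4
Reactants: 9 tetralin imide adduct
Product: 10 (1R,2S,3S,4R)-1-(3,4-dimethoxyphenyl)-3-(hydroxymethyl)-6,7-dimethoxy-2-methyltetralin-4-ol
Conditions: LiBH4 (2.5 equiv), MeOH (1.5 equiv), THF, 0 °C
Reagents that add atoms: none
Why: Reductive cleavage of N-acyloxazolidinones with LiBH4 is the standard conversion of β-hydroxy imides into 1,3-diols, it attacks the exocyclic carbonyl, touches no stereocentre (the change of the C3 descriptor is only a priority change) and is cold and fast enough to outrun retro-aldol opening.

Step 5
Reactants: 10 1,3-diol
Product: 11 (1R,2S,3S,4R)-1-(3,4-dimethoxyphenyl)-4-hydroxy-6,7-dimethoxy-2-methyltetralin-3-ylmethyl 4-methylbenzenesulfonate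
Conditions: TsCl (1.05 equiv), Et3N, DMAP (cat.), CH2Cl2, 0 °C
Reagents that add atoms: p-toluenesulfonyl chloride, Cc1ccc(S(=O)(=O)Cl)cc1
Why: In this selective sulfonylation the unhindered primary hydroxyl should consume one equivalent of TsCl much faster than the secondary benzylic hydroxyl flanked by ring A and C3, and no stereocentre takes part.

Step 6
Reactants: 11 primary monotosylate
Product: 12 (1R,2S,3R,4R)-1-(3,4-dimethoxyphenyl)-6,7-dimethoxy-2,3-dimethyltetralin-4-ol
Conditions: LiEt3BH (3 equiv), THF, 0 °C → rt, 11 added to the hydride
Reagents that add atoms: none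
Why: SN2 displacement of a primary tosylate by the highly nucleophilic LiEt3BH is the usual path from 1,3-diol monotosylates to methyl carbinols, inverse addition keeps hydride delivery ahead of any reaction of the boron-complexed C4 alkoxide, and C3 is untouched because substitution occurs at the exocyclic carbon.

Step 7
Reactants: 12 benzylic alcohol
Product: 13 (1R,2S)-1-(3,4-dimethoxyphenyl)-6,7-dimethoxy-2,3-dimethyl-1,2-dihydronaphthalene (target)
Conditions: p-TsOH·H2O (5 mol%), 4 Å MS, toluene, rt → 40 °C, short contact time
Reagents that add atoms: none
Why: In this acid-catalysed E1 dehydration the C4 cation is stabilised by the para methoxy group at C7 and has C3–H as its only β-hydrogen, so only the C3=C4 styrene can form, while C1 and C2 lie outside the ionising system and carry the 1R,2S pair unchanged into the target.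

Compound list
1 | (2-formyl-4,5-dimethoxyphenyl)boronic acid | COc1cc(C=O)c(B(O)O)cc1OC | starting material
2 | 3,4-dimethoxybenzyl chloride | COc1ccc(CCl)cc1OC | starting material
3 | 2-(3,4-dimethoxybenzyl)-4,5-dimethoxybenzaldehyde | COc1ccc(Cc2cc(OC)c(OC)cc2C=O)cc1OC | intermediate
4 | oxazolidin-2-one | O=C1NCCO1 | starting material
5 | (E)-crotonyl chloride | C/C=C/C(=O)Cl | starting material
6 | lithium 2-oxooxazolidin-3-ide | [Li+].O=C1[N-]CCO1 | intermediate
7 | (E)-3-(but-2-enoyl)oxazolidin-2-one | C/C=C/C(=O)N1CCOC1=O | intermediate
8 | (E,E)-α-hydroxy-α′-(3,4-dimethoxyphenyl)-4,5-dimethoxy-o-quinodimethane (photodienol, held on titanium) | O/C=C1/C(=C/c2ccc(OC)c(OC)c2)C=C(OC)C(OC)=C1 | intermediate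
9 | (1R,2S,3R,4R)-1-(3,4-dimethoxyphenyl)-4-hydroxy-6,7-dimethoxy-2-methyl-3-[(2-oxooxazolidin-3-yl)carbonyl]tetralin | COc1ccc([C@@H]2c3cc(OC)c(OC)cc3[C@H](O)[C@H](C(=O)N4CCOC4=O)[C@H]2C)cc1OC | intermediate
10 | (1R,2S,3S,4R)-1-(3,4-dimethoxyphenyl)-3-(hydroxymethyl)-6,7-dimethoxy-2-methyltetralin-4-ol | COc1ccc([C@@H]2c3cc(OC)c(OC)cc3[C@H](O)[C@H](CO)[C@H]2C)cc1OC | intermediate
11 | primary monotosylate of 10, (1R,2S,3S,4R) | COc1ccc([C@@H]2c3cc(OC)c(OC)cc3[C@H](O)[C@H](COS(=O)(=O)c4ccc(C)cc4)[C@H]2C)cc1OC | intermediate
12 | (1R,2S,3R,4R)-1-(3,4-dimethoxyphenyl)-6,7-dimethoxy-2,3-dimethyltetralin-4-ol | COc1ccc([C@@H]2c3cc(OC)c(OC)cc3[C@H](O)[C@H](C)[C@H]2C)cc1OC | intermediate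
13 | (1R,2S)-1-(3,4-dimethoxyphenyl)-6,7-dimethoxy-2,3-dimethyl-1,2-dihydronaphthalene | COc1ccc([C@@H]2c3cc(OC)c(OC)cc3C=C(C)[C@H]2C)cc1OC | target

Total step count: 7. Longest linear sequence: 6 (steps 1, 3, 4, 5, 6, 7; step 2 is a one-step side branch).

Steps most likely to fail

1. Step 3.
   - What may go wrong: the non-covalently bound ligand may discriminate the two faces only partly. Endo/exo control may erode, which would carry over into the C1/C2 relation. The short-lived dienol may be captured too slowly by a β-substituted dienophile. The crotonoyl unit may isomerise E→Z under irradiation.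
   - Fallback: stereocontrol is moved from the ligand to a covalently bound auxiliary. The fallback sets out from 3. The dienophile (S)-4-benzyl-3-[(E)-but-2-enoyl]oxazolidin-2-one F1 is prepared from 5 and (S)-4-benzyloxazolidin-2-one in the manner of step 2. It is irradiated with 3 at 365 nm in the presence of achiral Ti(OiPr)4.
   - In the chelated s-cis imide the benzyl group covers the Cα-Re face, so the dienol should add to the Cα-Si face and give the auxiliary-bearing adduct (1R,2S,3R,4R)-3-{[(4S)-4-benzyl-2-oxooxazolidin-3-yl]carbonyl}tetralin F2. Its stereoisomers are diastereomers and can be separated by chromatography or crystallisation.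
   - LiBH4 cleavage as in step 4 comes back to the route at 10.

2. Step 6.
   - What may go wrong: the C4 alkoxide generated by the hydride may act before displacement is complete. It could close onto the CH2OTs carbon to give a cis-fused oxetane, or push a Grob-type cleavage of the C3–C4 bond.
   - Fallback: the polar, basic reduction is replaced by a neutral radical one. The fallback sets out from 11. Finkelstein exchange (NaI, acetone, reflux) gives the primary iodide (1R,2S,3R,4R)-3-(iodomethyl)tetralin-4-ol F3.
   - F3 is reduced with Bu3SnH/AIBN in toluene at 80 °C. No alkoxide is ever present, and hydrogen transfer to the primary radical is far faster than β-scission of an unstrained ring. The sequence comes back to the route at 12.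

3. Step 1.
   - What may go wrong: the ortho-formyl boronic acid may protodeboronate, and the solvolysis-prone benzylic chloride may hydrolyse or homocouple in the aqueous basic medium.
   - Fallback: the polarity of the coupling is reversed and water is excluded. The fallback sets out from 2. Zinc insertion (Zn dust, LiCl, THF, rt) gives 3,4-dimethoxybenzylzinc chloride F4.
   - F4 undergoes Negishi coupling with commercial 2-bromo-4,5-dimethoxybenzaldehyde (Pd(OAc)2/SPhos, THF, rt). The ortho-formyl group speeds oxidative addition, while the electron-rich aldehyde is a poor electrophile for the organozinc reagent. The coupling comes back to the route at 3.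

Further compounds
F1 | step 3 | (S)-4-benzyl-3-[(E)-but-2-enoyl]oxazolidin-2-one | C/C=C/C(=O)N1[C@@H](Cc2ccccc2)COC1=O
F2 | step 3 | (1R,2S,3R,4R)-3-{[(4S)-4-benzyl-2-oxooxazolidin-3-yl]carbonyl}-1-(3,4-dimethoxyphenyl)-4-hydroxy-6,7-dimethoxy-2-methyltetralin | COc1ccc([C@@H]2c3cc(OC)c(OC)cc3[C@H](O)[C@H](C(=O)N4[C@@H](Cc5ccccc5)COC4=O)[C@H]2C)cc1OC
F3 | step 6 | (1R,2S,3R,4R)-1-(3,4-dimethoxyphenyl)-3-(iodomethyl)-6,7-dimethoxy-2-methyltetralin-4-ol | COc1ccc([C@@H]2c3cc(OC)c(OC)cc3[C@H](O)[C@H](CI)[C@H]2C)cc1OC
F4 | step 1 | 3,4-dimethoxybenzylzinc chloride | COc1ccc(C[Zn]Cl)cc1OC
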